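**Retrosynthetic overview**

1. The two esters go on last: the anti-7,9-diol monoester comes from β-hydroxy ketone 18 (C7–OH, C9=O) by Evans–Tishchenko reduction with 3-methylbutanal, then O9 is acylated; the C1 enone is made at the end by oxidation/dehydrogenation of a C1 carbinol.
2. Key disconnection C9–C10: tricycle 18 comes from bicyclo[3.1.1]heptane 15, which carries an exocyclic methylene at C10 and a nitrile-terminated chain on C5. Hydrogen-atom transfer to the CH2 creates the C10 methyl and a tertiary radical that closes the seven-membered ring on the nitrile carbon C9.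
3. Enabling feature: the cyclobutane ring C4–C5–C11–C10 holds C10 and the C5 chain cis-1,3 on the face opposite the C1–C2–C3 bridge, and the C6 gem-dimethyl group folds the chain, so C9 sits over C10.
4. 15 comes from cyclobutanone 14, made from acyclic amide 11 by intramolecular keteniminium–alkene [2+2]; the chain stereocentres C7, C1 and C3 come from a ketoreductase reduction, a vinylogous Mukaiyama aldol and a CuH conjugate reduction.
5. Ring order: cyclobutane and six-membered ring together (step 10), then the seven-membered ring (step 12).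

Key step: step 12

Locants (longipinane numbering, used for all compounds): C1 ketone carbon, C2=C3 enone alkene (C3 bears the methyl), C4 and C11 cyclobutane bridgeheads (C11 next to C1), C5 cyclobutane CH, C6 gem-dimethyl carbon, C7 isovalerate carbinol, C8 CH2, C9 senecioate carbinol, C10 methyl-bearing quaternary carbon.

Assumption: methyl 2,2-dimethylbut-3-enoate is taken as commercially available; for the three catalyst-controlled steps the catalyst enantiomer is the one that gives the descriptor shown.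

**Step 1**
Reactants: 1 methyl 2,2-dimethylbut-3-enoate
Product: 2 4,4-dimethyl-3-oxohex-5-enenitrile
Conditions: MeCN, n-BuLi, THF, −78 °C → rt; aq. HCl
Reagents that add atoms: acetonitrile, CC#N
Why: Claisen-type acylation of lithioacetonitrile by the non-enolisable ester; the second equivalent of anion deprotonates the β-ketonitrile as it forms, which should stop over-addition.

**Step 2**
Reactants: 2 4,4-dimethyl-3-oxohex-5-enenitrile
Product: 3 (3R)-3-hydroxy-4,4-dimethylhex-5-enenitrile
Conditions: ketoreductase (R-selective), NADP+ (cat.), iPrOH, phosphate buffer pH 7, 30 °C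
Reagents that add atoms: none
Why: Enzymatic ketone reduction by a ketoreductase, a class that accepts tert-alkyl β-ketonitriles such as pivaloylacetonitrile; hydride delivery from NADPH to one carbonyl face in the active site should set the future C7 as R.

**Step 3**
Reactants: 3 (3R)-3-hydroxy-4,4-dimethylhex-5-enenitrile
Product: 4 (3R)-4,4-dimethyl-3-(triethylsilyloxy)hex-5-enenitrile
Conditions: Et3SiCl, imidazole, DMF, rt
Reagents that add atoms: chlorotriethylsilane, CC[Si](Cl)(CC)CC
Why: Standard silylation; the triethylsilyl ether masks O7 until after the key step and can later be removed in the presence of the tert-butyldimethylsilyl ether.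

**Step 4**
Reactants: 4 (3R)-4,4-dimethyl-3-(triethylsilyloxy)hex-5-enenitrile
Product: 5 (3R,5E)-4,4-dimethyl-7-oxo-3-(triethylsilyloxy)hept-5-enenitrile
Conditions: (E)-but-2-enal (excess), second-generation Hoveyda–Grubbs catalyst RuCl2(H2IMes)(=CH-C6H4-2-OiPr) (cat.), CH2Cl2, 40 °C
Reagents that add atoms: (E)-but-2-enal, C/C=C/C=O
Why: Olefin cross-metathesis; the vinyl group on a quaternary carbon does not homodimerise and the enal partner is electron-poor, so the cross product should form selectively as the E isomer.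

**Step 5**
Reactants: 6 methyl 3-methylbut-2-enoate
Product: 7 tert-butyl[(1-methoxy-3-methylbuta-1,3-dien-1-yl)oxy]dimethylsilane
Conditions: LiN(iPr)2, THF/DMPU, −78 °C; tBuMe2SiCl
Reagents that add atoms: tert-butyl(chloro)dimethylsilane, CC(C)(C)[Si](C)(C)Cl
Why: γ-Deprotonation of the senecioate and O-silylation of the dienolate gives the silyl dienol ether (silyl ketene acetal) needed for the vinylogous aldol.

**Step 6**
Reactants: 5 (3R,5E)-4,4-dimethyl-7-oxo-3-(triethylsilyloxy)hept-5-enenitrile; 7 tert-butyl[(1-methoxy-3-methylbuta-1,3-dien-1-yl)oxy]dimethylsilane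
Product: 8 methyl (2E,5S,6E,9R)-10-cyano-5-hydroxy-3,8,8-trimethyl-9-(triethylsilyloxy)deca-2,6-dienoate
Conditions: SiCl4, chiral binaphthyldiamine bisphosphoramide (cat., enantiomer giving 5S), iPr2NEt, CH2Cl2, −78 °C; aq. NaHCO3/KF
Reagents that add atoms: none
Why: Lewis-base-catalysed, SiCl4-mediated vinylogous Mukaiyama aldol; the dienolate attacks through its γ-carbon in a 1,2-addition to the enal and the chiral phosphoramide–silicon cation selects the aldehyde face, which sets the C1 carbinol (5S in 8).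

**Step 7**
Reactants: 8 methyl (2E,5S,6E,9R)-10-cyano-5-hydroxy-3,8,8-trimethyl-9-(triethylsilyloxy)deca-2,6-dienoate
Product: 9 methyl (2E,5S,6E,9R)-5-(tert-butyldimethylsilyloxy)-10-cyano-3,8,8-trimethyl-9-(triethylsilyloxy)deca-2,6-dienoate
Conditions: tBuMe2SiCl, imidazole, DMF, rt
Reagents that add atoms: tert-butyl(chloro)dimethylsilane, CC(C)(C)[Si](C)(C)Cl
Why: Silylation of the allylic carbinol; the more robust silyl ether keeps O1 masked until both esters are in place.

**Step 8**
Reactants: 9 methyl (2E,5S,6E,9R)-5-(tert-butyldimethylsilyloxy)-10-cyano-3,8,8-trimethyl-9-(triethylsilyloxy)deca-2,6-dienoate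
Product: 10 methyl (3R,5S,6E,9R)-5-(tert-butyldimethylsilyloxy)-10-cyano-3,8,8-trimethyl-9-(triethylsilyloxy)dec-6-enoate
Conditions: Cu(OAc)2·H2O (cat.), DTBM-SEGPHOS (cat., enantiomer giving 3R), (EtO)2MeSiH, tBuOH, toluene, 0 °C → rt
Reagents that add atoms: none
Why: Asymmetric copper hydride conjugate reduction of a β,β-disubstituted enoate; ligand-controlled hydride delivery to the β-carbon sets C3 as R, and the isolated alkene and the nitrile are not touched.

**Step 9**
Reactants: 10 methyl (3R,5S,6E,9R)-5-(tert-butyldimethylsilyloxy)-10-cyano-3,8,8-trimethyl-9-(triethylsilyloxy)dec-6-enoate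
Product: 11 (3R,5S,6E,9R)-5-(tert-butyldimethylsilyloxy)-10-cyano-3,8,8-trimethyl-1-(pyrrolidin-1-yl)-9-(triethylsilyloxy)dec-6-en-1-one
Conditions: pyrrolidine, AlMe3, CH2Cl2, 0 °C → rt; aq. potassium sodium tartrate
Reagents that add atoms: pyrrolidine, C1CCNC1
Why: Aluminium amide aminolysis of the methyl ester, which is faster than attack on the nitrile at room temperature, gives the tertiary amide needed for keteniminium formation.

**Step 10**
Reactants: 11 (3R,5S,6E,9R)-5-(tert-butyldimethylsilyloxy)-10-cyano-3,8,8-trimethyl-1-(pyrrolidin-1-yl)-9-(triethylsilyloxy)dec-6-en-1-one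
Product: 14 (3R)-4-[(1S,2S,4R,5S,7S)-2-(tert-butyldimethylsilyloxy)-4-methyl-6-oxobicyclo[3.1.1]heptan-7-yl]-4-methyl-3-(triethylsilyloxy)pentanenitrile, via keteniminium triflate 12 (not isolated), via cyclobutaniminium triflate 13 (not isolated)
Conditions: Tf2O, 2,4,6-collidine, ClCH2CH2Cl, 0 → 80 °C; then aq. NaHCO3, rt
Reagents that add atoms: water, O
Why: Intramolecular keteniminium–alkene [2+2] cycloaddition followed by iminium hydrolysis: the electrophilic carbon C10 should bond to C11 (crossed mode, bicyclo[3.1.1]) because positive charge at C11 would sit next to the C1 silyloxy carbon and C5 is neopentyl, the E alkene places the C6 chain anti to the three-carbon bridge, and a chair-like transition state with the C3 methyl and C1 silyloxy groups equatorial is expected to set C4, C5 and C11; a minor facial isomer would be removed by chromatography.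

**Step 11**
Reactants: 14 (3R)-4-[(1S,2S,4R,5S,7S)-2-(tert-butyldimethylsilyloxy)-4-methyl-6-oxobicyclo[3.1.1]heptan-7-yl]-4-methyl-3-(triethylsilyloxy)pentanenitrile
Product: 15 (3R)-4-[(1R,2S,4R,5S,7S)-2-(tert-butyldimethylsilyloxy)-4-methyl-6-methylidenebicyclo[3.1.1]heptan-7-yl]-4-methyl-3-(triethylsilyloxy)pentanenitrile
Conditions: Ph3PCH3Br, KOtBu, THF, 0 °C → rt
Reagents that add atoms: methyltriphenylphosphonium bromide, C[P+](c1ccccc1)(c1ccccc1)c1ccccc1.[Br-]
Why: Wittig methylenation of the strained, non-enolisable cyclobutanone (both α-carbons are bridgeheads) installs the carbon that becomes the C10 methyl group.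

**Step 12**
Reactants: 15 (3R)-4-[(1R,2S,4R,5S,7S)-2-(tert-butyldimethylsilyloxy)-4-methyl-6-methylidenebicyclo[3.1.1]heptan-7-yl]-4-methyl-3-(triethylsilyloxy)pentanenitrile
Product: 18 (1S,3R,4S,5S,7R,10R,11R)-1-(tert-butyldimethylsilyloxy)-7-hydroxylongipinan-9-one, via ketimine 16 (not isolated), via triethylsilyl ketone 17 (not isolated)
Conditions: Fe(acac)3 (cat.), PhSiH3, EtOH, degassed, 60 °C; then AcOH/THF/H2O, 40 °C
Reagents that add atoms: water, O
Why: Proposed new method: a trivalent iron hydride formed from Fe(acac)3 and PhSiH3 transfers a hydrogen atom to the exocyclic CH2 of 15, which creates the C10 methyl group and a tertiary cyclobutyl radical at C10; this radical adds to the nitrile carbon C9, and the iminyl radical is reduced by divalent iron and protonated to ketimine 16, which the acid work-up hydrolyses, with loss of the triethylsilyl group, to 18. The closest known reaction type is the Fe(acac)3/PhSiH3 HAT-initiated 5-exo and 6-exo cyclisation of alkenyl nitriles to cyclic ketones, together with HAT-initiated alkene–ketone cyclisations; here the mode is 7-exo-dig and it closes the seven-membered ring C5–C6–C7–C8–C9–C10–C11. The only new stereocentre, C10, is fixed by the tether: the chain on C5 is cis-1,3 to C10 across the cyclobutane on the face away from the C1–C2–C3 bridge, so C9 can bond only from that face and the methyl group ends syn to the bridge. The step needs the cyclisation to outrun simple reduction of the radical and 1,5-hydrogen transfer from C7; the rigid cis-1,3 cyclobutane scaffold and the C6 gem-dimethyl group hold C9 within reach of C10, no second alkene is present, and a cyclobutyl (not cyclobutylcarbinyl) radical does not ring-open readily. Reduction of the iminyl radical makes the addition irreversible, and delivering C9 as a ketone leaves its configuration to the next step.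

**Step 13**
Reactants: 18 (1S,3R,4S,5S,7R,10R,11R)-1-(tert-butyldimethylsilyloxy)-7-hydroxylongipinan-9-one
Product: 19 (1S,3R,4S,5S,7R,9R,10R,11R)-1-(tert-butyldimethylsilyloxy)-9-hydroxylongipinan-7-yl 3-methylbutanoate
Conditions: 3-methylbutanal (excess), SmI2 (cat.), THF, −10 °C
Reagents that add atoms: 3-methylbutanal, CC(C)CC=O
Why: Evans–Tishchenko reduction: the samarium-bound hemiacetal formed on O7 delivers hydride intramolecularly to the C9 ketone from the face of O7, so C9–OH should form anti to O7 (9R) while O7 leaves as the 3-methylbutanoate, which installs the first ester and differentiates the two oxygens in one operation.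

**Step 14**
Reactants: 19 (1S,3R,4S,5S,7R,9R,10R,11R)-1-(tert-butyldimethylsilyloxy)-9-hydroxylongipinan-7-yl 3-methylbutanoate
Product: 20 (1S,3R,4S,5S,7R,9R,10R,11R)-1-(tert-butyldimethylsilyloxy)-7-(3-methylbutanoyloxy)longipinan-9-yl 3-methylbut-2-enoate
Conditions: 3-methylbut-2-enoyl chloride, pyridine, DMAP (cat.), CH2Cl2, 0 °C → rt
Reagents that add atoms: 3-methylbut-2-enoyl chloride, CC(C)=CC(=O)Cl
Why: Acylation of the only free hydroxyl with the acid chloride under weakly basic conditions, chosen to limit deconjugation of the senecioate and 1,3-acyl migration.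

**Step 15**
Reactants: 20 (1S,3R,4S,5S,7R,9R,10R,11R)-1-(tert-butyldimethylsilyloxy)-7-(3-methylbutanoyloxy)longipinan-9-yl 3-methylbut-2-enoate
Product: 21 (1S,3R,4S,5S,7R,9R,10R,11R)-1-hydroxy-7-(3-methylbutanoyloxy)longipinan-9-yl 3-methylbut-2-enoate
Conditions: HF·pyridine, THF/pyridine, 0 °C → rt
Reagents that add atoms: none
Why: Buffered fluoride cleavage of the silyl ether, non-basic so that the two esters neither migrate nor hydrolyse.

**Step 16**
Reactants: 21 (1S,3R,4S,5S,7R,9R,10R,11R)-1-hydroxy-7-(3-methylbutanoyloxy)longipinan-9-yl 3-methylbut-2-enoate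
Product: 23 (4R,5S,7R,9R,10R,11R)-7-(3-methylbutanoyloxy)-1-oxolongipin-2-en-9-yl 3-methylbut-2-enoate (target CNP0335239.1), via saturated ketone 22 (not isolated)
Conditions: IBX (excess), DMSO, 75 °C
Reagents that add atoms: none
Why: Hypervalent iodine (IBX) oxidation of the carbinol to the C1 ketone and then α,β-dehydrogenation; the ketone can enolise only toward C2 because C11 is a bridgehead, so the C2=C3 enone is the only possible product and the C3 stereocentre is removed.

**Compound list**

1 | methyl 2,2-dimethylbut-3-enoate | C=CC(C)(C)C(=O)OC | starting material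
2 | 4,4-dimethyl-3-oxohex-5-enenitrile | C=CC(C)(C)C(=O)CC#N | intermediate
3 | (3R)-3-hydroxy-4,4-dimethylhex-5-enenitrile | C=CC(C)(C)[C@H](O)CC#N | intermediate
4 | (3R)-4,4-dimethyl-3-(triethylsilyloxy)hex-5-enenitrile | C=CC(C)(C)[C@H](O[Si](CC)(CC)CC)CC#N | intermediate
5 | (3R,5E)-4,4-dimethyl-7-oxo-3-(triethylsilyloxy)hept-5-enenitrile | O=C/C=C/C(C)(C)[C@H](O[Si](CC)(CC)CC)CC#N | intermediate
6 | methyl 3-methylbut-2-enoate | COC(=O)C=C(C)C | starting material
7 | tert-butyl[(1-methoxy-3-methylbuta-1,3-dien-1-yl)oxy]dimethylsilane | COC(=CC(C)=C)O[Si](C)(C)C(C)(C)C | intermediate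
8 | methyl (2E,5S,6E,9R)-10-cyano-5-hydroxy-3,8,8-trimethyl-9-(triethylsilyloxy)deca-2,6-dienoate | COC(=O)/C=C(\C)C[C@H](O)/C=C/C(C)(C)[C@H](O[Si](CC)(CC)CC)CC#N | intermediate
9 | methyl (2E,5S,6E,9R)-5-(tert-butyldimethylsilyloxy)-10-cyano-3,8,8-trimethyl-9-(triethylsilyloxy)deca-2,6-dienoate | COC(=O)/C=C(\C)C[C@H](O[Si](C)(C)C(C)(C)C)/C=C/C(C)(C)[C@H](O[Si](CC)(CC)CC)CC#N | intermediate
10 | methyl (3R,5S,6E,9R)-5-(tert-butyldimethylsilyloxy)-10-cyano-3,8,8-trimethyl-9-(triethylsilyloxy)dec-6-enoate | COC(=O)C[C@H](C)C[C@H](O[Si](C)(C)C(C)(C)C)/C=C/C(C)(C)[C@H](O[Si](CC)(CC)CC)CC#N | intermediate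
11 | (3R,5S,6E,9R)-5-(tert-butyldimethylsilyloxy)-10-cyano-3,8,8-trimethyl-1-(pyrrolidin-1-yl)-9-(triethylsilyloxy)dec-6-en-1-one | O=C(C[C@H](C)C[C@H](O[Si](C)(C)C(C)(C)C)/C=C/C(C)(C)[C@H](O[Si](CC)(CC)CC)CC#N)N1CCCC1 | intermediate
12 | keteniminium triflate from 11 (N-alkenylidene pyrrolidinium, chain stereocentres as in 11) | C1CC[N+](C1)=C=C[C@H](C)C[C@H](O[Si](C)(C)C(C)(C)C)/C=C/C(C)(C)[C@H](O[Si](CC)(CC)CC)CC#N.[O-]S(=O)(=O)C(F)(F)F | intermediate (not isolated)
13 | cyclobutaniminium triflate (pyrrolidinium iminium of ketone 14, same configuration) | C1CC[N+](C1)=C1[C@H]2[C@@H](C(C)(C)[C@H](O[Si](CC)(CC)CC)CC#N)[C@@H]1[C@H](C)C[C@@H]2O[Si](C)(C)C(C)(C)C.[O-]S(=O)(=O)C(F)(F)F | intermediate (not isolated)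
14 | (3R)-4-[(1S,2S,4R,5S,7S)-2-(tert-butyldimethylsilyloxy)-4-methyl-6-oxobicyclo[3.1.1]heptan-7-yl]-4-methyl-3-(triethylsilyloxy)pentanenitrile (silyloxy and methyl groups cis to the chain-bearing bridge, chain anti to the three-carbon bridge) | O=C1[C@H]2[C@@H](C(C)(C)[C@H](O[Si](CC)(CC)CC)CC#N)[C@@H]1[C@H](C)C[C@@H]2O[Si](C)(C)C(C)(C)C | intermediate
15 | (3R)-4-[(1R,2S,4R,5S,7S)-2-(tert-butyldimethylsilyloxy)-4-methyl-6-methylidenebicyclo[3.1.1]heptan-7-yl]-4-methyl-3-(triethylsilyloxy)pentanenitrile | C=C1[C@H]2[C@@H](C(C)(C)[C@H](O[Si](CC)(CC)CC)CC#N)[C@@H]1[C@H](C)C[C@@H]2O[Si](C)(C)C(C)(C)C | intermediate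
16 | (1S,3R,4S,5S,7R,10R,11R)-1-(tert-butyldimethylsilyloxy)-7-(triethylsilyloxy)longipinan-9-imine | N=C1C[C@@H](O[Si](CC)(CC)CC)C(C)(C)[C@@H]2[C@H]3[C@@H](O[Si](C)(C)C(C)(C)C)C[C@@H](C)[C@@H]2[C@]31C | intermediate (not isolated)
17 | (1S,3R,4S,5S,7R,10R,11R)-1-(tert-butyldimethylsilyloxy)-7-(triethylsilyloxy)longipinan-9-one | O=C1C[C@@H](O[Si](CC)(CC)CC)C(C)(C)[C@@H]2[C@H]3[C@@H](O[Si](C)(C)C(C)(C)C)C[C@@H](C)[C@@H]2[C@]31C | intermediate (not isolated)
18 | (1S,3R,4S,5S,7R,10R,11R)-1-(tert-butyldimethylsilyloxy)-7-hydroxylongipinan-9-one | O=C1C[C@@H](O)C(C)(C)[C@@H]2[C@H]3[C@@H](O[Si](C)(C)C(C)(C)C)C[C@@H](C)[C@@H]2[C@]31C | intermediate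
19 | (1S,3R,4S,5S,7R,9R,10R,11R)-1-(tert-butyldimethylsilyloxy)-9-hydroxylongipinan-7-yl 3-methylbutanoate | O[C@@H]1C[C@@H](OC(=O)CC(C)C)C(C)(C)[C@@H]2[C@H]3[C@@H](O[Si](C)(C)C(C)(C)C)C[C@@H](C)[C@@H]2[C@]31C | intermediate
20 | (1S,3R,4S,5S,7R,9R,10R,11R)-1-(tert-butyldimethylsilyloxy)-7-(3-methylbutanoyloxy)longipinan-9-yl 3-methylbut-2-enoate | CC(C)=CC(=O)O[C@@H]1C[C@@H](OC(=O)CC(C)C)C(C)(C)[C@@H]2[C@H]3[C@@H](O[Si](C)(C)C(C)(C)C)C[C@@H](C)[C@@H]2[C@]31C | intermediate
21 | (1S,3R,4S,5S,7R,9R,10R,11R)-1-hydroxy-7-(3-methylbutanoyloxy)longipinan-9-yl 3-methylbut-2-enoate | CC(C)=CC(=O)O[C@@H]1C[C@@H](OC(=O)CC(C)C)C(C)(C)[C@@H]2[C@H]3[C@@H](O)C[C@@H](C)[C@@H]2[C@]31C | intermediate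
22 | (3R,4S,5S,7R,9R,10R,11R)-7-(3-methylbutanoyloxy)-1-oxolongipinan-9-yl 3-methylbut-2-enoate | CC(C)=CC(=O)O[C@@H]1C[C@@H](OC(=O)CC(C)C)C(C)(C)[C@@H]2[C@H]3C(=O)C[C@@H](C)[C@@H]2[C@]31C | intermediate (not isolated)
23 | (4R,5S,7R,9R,10R,11R)-7-(3-methylbutanoyloxy)-1-oxolongipin-2-en-9-yl 3-methylbut-2-enoate (CNP0335239.1) | CC(C)=CC(=O)O[C@@H]1C[C@@H](OC(=O)CC(C)C)C(C)(C)[C@@H]2[C@H]3C(=O)C=C(C)[C@@H]2[C@]31C | target

**Step count and risks**

Total step count: 16. Longest linear sequence: 15 steps (steps 1–4 and 6–16, from compound 1); step 5 is a one-step side branch.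

Steps most likely to fail:

1. Step 12 (Proposed new method). What may go wrong: the 7-exo addition of the tertiary radical to the nitrile is slow, so simple reduction of the radical or 1,5-hydrogen transfer from C7 may win. The fallback uses known chemistry and sets out from 15. Reduction of the nitrile with iBu2AlH (toluene, −78 °C, acid work-up) should give the aldehyde (3R)-4-[(1R,2S,4R,5S,7S)-2-(tert-butyldimethylsilyloxy)-4-methyl-6-methylidenebicyclo[3.1.1]heptan-7-yl]-4-methyl-3-(triethylsilyloxy)pentanal F1. A cobalt-hydride HAT, branch-selective reductive alkene–aldehyde coupling (Co(salen) catalyst, CrCl2, PhSiH3) would then capture the C10 radical with divalent chromium, and the alkylchromium would add to the aldehyde in a Nozaki–Hiyama–Kishi-type ring closure. This should give (1S,3R,4S,5S,7R,10R,11R)-1-(tert-butyldimethylsilyloxy)-7-(triethylsilyloxy)longipinan-9-ol F2 as a mixture of C9 epimers. Dess–Martin oxidation converges both epimers on ketone 17, where the fallback returns to the route; the acid treatment of step 12 then gives 18.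

2. Step 10. What may go wrong: poor facial selectivity between the competing transition states, and leakage into the fused bicyclo[3.2.0] mode through the cationic intermediate. The fallback replaces substrate control by auxiliary control and sets out from 10. Aluminium amide aminolysis with (2R,5R)-2,5-dimethylpyrrolidine (AlMe3, CH2Cl2) should give the C2-symmetric amide (3R,5S,6E,9R)-5-(tert-butyldimethylsilyloxy)-10-cyano-1-[(2R,5R)-2,5-dimethylpyrrolidin-1-yl]-3,8,8-trimethyl-9-(triethylsilyloxy)dec-6-en-1-one F3. Its chiral keteniminium salt (Tf2O, collidine, then aqueous hydrolysis) undergoes the same [2+2] with the auxiliary reinforcing the facial preference; this pairing is assumed matched, and the antipodal amine would be used otherwise. The fallback returns to the route at 14.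

3. Step 13. What may go wrong: the hindered C9 ketone, flanked by the quaternary C10, may resist the intramolecular hydride transfer, or retro-aldol cleavage of the β-hydroxy ketone may compete. The fallback separates ester formation from reduction and sets out from 18. Acylation of O7 with 3-methylbutanoic anhydride (Sc(OTf)3 cat., MeCN, 0 °C) should give (1S,3R,4S,5S,7R,10R,11R)-1-(tert-butyldimethylsilyloxy)-9-oxolongipinan-7-yl 3-methylbutanoate F4. A reagent-controlled Corey–Bakshi–Shibata reduction ((S)-2-methyl-CBS-oxazaborolidine, catecholborane, toluene, −40 °C) differentiates the quaternary C10 side from the C8 methylene side of the ketone and should deliver the 9R alcohol. The fallback returns to the route at 19.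

**Further compounds**

F1 | step 12 | (3R)-4-[(1R,2S,4R,5S,7S)-2-(tert-butyldimethylsilyloxy)-4-methyl-6-methylidenebicyclo[3.1.1]heptan-7-yl]-4-methyl-3-(triethylsilyloxy)pentanal | C=C1[C@H]2[C@@H](C(C)(C)[C@H](O[Si](CC)(CC)CC)CC=O)[C@@H]1[C@H](C)C[C@@H]2O[Si](C)(C)C(C)(C)C
F2 | step 12 | (1S,3R,4S,5S,7R,10R,11R)-1-(tert-butyldimethylsilyloxy)-7-(triethylsilyloxy)longipinan-9-ol, both C9 epimers | OC1C[C@@H](O[Si](CC)(CC)CC)C(C)(C)[C@@H]2[C@H]3[C@@H](O[Si](C)(C)C(C)(C)C)C[C@@H](C)[C@@H]2[C@]31C
F3 | step 10 | (3R,5S,6E,9R)-5-(tert-butyldimethylsilyloxy)-10-cyano-1-[(2R,5R)-2,5-dimethylpyrrolidin-1-yl]-3,8,8-trimethyl-9-(triethylsilyloxy)dec-6-en-1-one | O=C(C[C@H](C)C[C@H](O[Si](C)(C)C(C)(C)C)/C=C/C(C)(C)[C@H](O[Si](CC)(CC)CC)CC#N)N1[C@H](C)CC[C@H]1C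
F4 | step 13 | (1S,3R,4S,5S,7R,10R,11R)-1-(tert-butyldimethylsilyloxy)-9-oxolongipinan-7-yl 3-methylbutanoate | O=C1C[C@@H](OC(=O)CC(C)C)C(C)(C)[C@@H]2[C@H]3[C@@H](O[Si](C)(C)C(C)(C)C)C[C@@H](C)[C@@H]2[C@]31C
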